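The runs were generated by integration on assumed constants.

If D in the violet flask stops falling well inside 6.0 h, the answer at 6.0 h is a reading and no extrapolation is needed, so I sorted the violet run by time scale.

| setting | violet | flask |
|---|---|---|
| Q | 0.19 M | 0.19 M |
| remark | the very flask that is asked about, followed so far |  |
| time |  | 6.0 h |

violet run (percent of the Q charged)

| time / min | Q / % | D / % | G / % |
|---|---|---|---|
| 15.0 | 0 | 93.8 | 3.3 |
| 30.0 | 0 | 91.9 | 3.9 |
| 40.0 | 0.9 | 90.9 | 4.1 |
| 60.0 | 0.4 | 88.8 | 4.8 |
| 80.0 | 0.4 | 89.8 | 5.3 |

(standard deviation of a reading: 0.5 percentage points)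

- at the start none of Q is in solution
- what has only dissolved of Q counts as not reacted
- a reading or a percentage of D counts all its forms, free or not

- part of the Q that has turned into other species by 6.0 h (what has only dissolved does not count)
- how much D there is at 6.0 h, in percent of the Q charged
- how much G there is at 6.0 h, in percent of the Q charged
- how much E there is at 6.0 h, in percent of the Q charged

On the fastest rung stood Q, which already read 0% at 15.0 min, with D at 93.8%. On the next rung D fell, but it slowed: the mean of its last two readings is 89.3%, and I took that as a plateau, with a scatter of 0.5 percentage points on each reading. The distance of D from that plateau shrank between 15.0 min and 30.0 min at a rate that gives a half-life of about 19.0 min. Because this is far shorter than 6.0 h, I expected the plateau to stand at 6.0 h, a bet on thermodynamic rather than kinetic control. Over the same readings G rose, from 3.3% at 15.0 min to 5.3% at 80.0 min.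

I carried one number, the rest concentration c_rest, meaning the material per litre that does not count as D: 20.3 mM. It leaves 10.7% of the charge for G, E and anything else.

The forecast gave conversion 99.8%, D 75.5%, G 11.5% and E 13%, reasoning “Extrapolating to 360 min gives D of about 75%”. My D stood higher, by 14 points.

The flask gave conversion 98.0%, D 88.6%, G 5.40% and E 2.72%. Counted in that D, crystals Z stood at 85.6% of the Q charged at 6.00 h. Its c_rest at 6.0 h comes to 21.7 mM, beside the 20.3 mM I read from the plateau.

    D ⇌ G (K = 1.80, k = 0.0961 /min)
    E ⇌ X (k = 0.00704 /min)
    Z ⇌ D, rate k3*(cs3 - [D]) while solid is left; crystals form when [D] > cs3 (solubility = 5.70 mM, k = 28.3 /min)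
    Q ⇌ X, rate k4*(cs4 - [X]) while solid is left; crystals form when [X] > cs4 (solubility = 0.100 M, k = 4.59 /min)
    X ⇌ D (K = 1.48, k = 2.18 /min)
    G ⇌ E (K = 0.503, k = 0.0233 /min)
    D ⇌ J (K = 0.420, k = 0.00798 /min)

For the neighbour flask with 0.11 M of Q, the same c_rest gives D 81.5%, whereas holding the percentage fixed gives 89.3%. The computed neighbour flask gave D 80.3%.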